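Ring B is grown on ring A instead of being coupled to it. The ether carbon C1' of ring B is linked through oxygen to ring A C6, whose neighbour C1 carries the ester carbon; C1' can therefore be the spiro C2 of a benzofuran-3-one whose C3 ketone is that ester in masked form. A Diels–Alder reaction between the exocyclic C1'=C6' enone of a Z 2-(2-silyloxyethylidene)-4-prenyloxybenzofuranone and a prenylated 1,3-dimethoxy-1-silyloxy diene forms C1'–C2' and C5'–C6' at once, closing ring B with O2', MeO-4', the C5' prenyl and the C6' CH2O group in place. Methoxide then cuts C3–C1' (retro-Claisen) and a dehydrogenation aromatizes ring B.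

Key step: step 8

Remark on numbering: ring A is C1–C6 (C1 bears CO2Me, C2 the prenyl ether, C6 the diaryl ether oxygen); ring B is C1'–C6' (C1' ether carbon, C2' O-prenyl, C4' OMe, C5' C-prenyl, C6' CH2OH); the furanone atoms are O1, C2 (= C1') and C3.
Remark on stereochemistry: the target is achiral; the stereocentres in 10 and 17–21 are formed without control (racemic diastereomer mixtures) and all are gone after step 10.

Step 1
Reactants: 1 methyl 2,6-dihydroxybenzoate; 2 prenyl bromide (1-bromo-3-methylbut-2-ene)
Product: 3 methyl 2-hydroxy-6-(3-methylbut-2-enyloxy)benzoate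
Conditions: 2 (1.05 equiv), K2CO3 (1.1 equiv), acetone, 50 °C
Reagents that add atoms: none
Why: Williamson mono-etherification; after the first alkylation the remaining phenol is tied up in a hydrogen bond to the ester carbonyl and is far less nucleophilic, so dialkylation should stay minor.

Step 2
Reactants: 3 methyl 2-hydroxy-6-(3-methylbut-2-enyloxy)benzoate; 4 methyl bromoacetate
Product: 5 methyl 2-(2-methoxy-2-oxoethoxy)-6-(3-methylbut-2-enyloxy)benzoate
Conditions: 4 (1.2 equiv), K2CO3, DMF, 60 °C
Reagents that add atoms: none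
Why: Williamson etherification of the hydrogen-bonded phenol with a reactive α-bromo ester in a dipolar aprotic solvent.

Step 3
Reactants: 5 methyl 2-(2-methoxy-2-oxoethoxy)-6-(3-methylbut-2-enyloxy)benzoate
Product: 8 4-(3-methylbut-2-enyloxy)benzofuran-3(2H)-one, via hydroxybenzofuran ester 6 (not isolated), via hydroxybenzofuran acid 7 (not isolated)
Conditions: KOt-Bu (1.2 equiv), THF, 0 → 25 °C; then 2 M aq NaOH, MeOH, 65 °C; then 1 M HCl to pH 2–3, 25 → 45 °C; under N2
Reagents that add atoms: none
Why: Dieckmann condensation (the OCH2CO2Me enolate is the only one available and closes the five-membered ring on the neighbouring aryl ester), then saponification and decarboxylation of the β-keto acid on mild acidification, which the aryl prenyl ether tolerates.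

Step 4
Reactants: 8 4-(3-methylbut-2-enyloxy)benzofuran-3(2H)-one; 9 (tert-butyldimethylsilyloxy)acetaldehyde
Product: 11 (2Z)-2-[2-(tert-butyldimethylsilyloxy)ethylidene]-4-(3-methylbut-2-enyloxy)benzofuran-3(2H)-one, via aldol adduct 10 (not isolated)
Conditions: 9 (1.5 equiv), neutral Al2O3 (Brockmann grade 1), CH2Cl2, 25 °C
Reagents that add atoms: none
Why: Aldol condensation at the acidic C2 methylene with surface-promoted dehydration; the Z alkene (CH2OSi on the O1 side, away from the C3 carbonyl) is the thermodynamic isomer, and excess aldehyde suppresses conjugate addition of a second benzofuranone.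

Step 5
Reactants: 12 methyl acetoacetate; 2 prenyl bromide
Product: 13 methyl 7-methyl-3-oxooct-6-enoate
Conditions: LiN(iPr)2 (2.2 equiv), THF, 0 °C; 2 (1.0 equiv), 0 → 25 °C; aq NH4Cl
Reagents that add atoms: none
Why: γ-Alkylation of the acetoacetate dianion, whose terminal (more basic) carbanion reacts with the primary allylic bromide by SN2 displacement.

Step 6
Reactants: 13 methyl 7-methyl-3-oxooct-6-enoate
Product: 15 methyl (2E)-3-methoxy-7-methylocta-2,6-dienoate, via dimethyl ketal 14 (not isolated)
Conditions: HC(OMe)3 (2 equiv), MeOH, TsOH·H2O (1 mol %), 25 °C; then NaOMe (5 mol %), 60 °C, MeOH distilled off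
Reagents that add atoms: trimethyl orthoformate, COC(OC)OC
Why: Acid-catalysed ketalization with the orthoformate as water scavenger, then base-induced E1cB loss of methanol (enol ether formation) to the conjugated E isomer, so the trisubstituted alkene never meets hot acid.

Step 7
Reactants: 15 methyl (2E)-3-methoxy-7-methylocta-2,6-dienoate
Product: 16 (3Z)-1,3-dimethoxy-7-methyl-1-(trimethylsilyloxy)octa-1,3,6-triene
Conditions: LiN(iPr)2 (1.1 equiv), THF, −78 °C; Me3SiCl, −78 → 0 °C; pentane, filtration, used crude
Reagents that add atoms: chlorotrimethylsilane, C[Si](C)(C)Cl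
Why: Vinylketene silyl acetal formation by γ-deprotonation (C4) of the vinylogous ester and O-silylation of the dienolate; the expected 3Z geometry (C5 trans to C2, least allylic strain) is the one that can reach the s-cis conformation.

Step 8
Reactants: 11 (2Z)-2-[2-(tert-butyldimethylsilyloxy)ethylidene]-4-(3-methylbut-2-enyloxy)benzofuran-3(2H)-one; 16 (3Z)-1,3-dimethoxy-7-methyl-1-(trimethylsilyloxy)octa-1,3,6-triene
Product: 18 6'-[(tert-butyldimethylsilyloxy)methyl]-4'-methoxy-5'-(3-methylbut-2-enyl)-4-(3-methylbut-2-enyloxy)-3H-spiro[benzofuran-2,1'-cyclohex[3]ene]-2',3-dione (racemic mixture of diastereomers), via silyl methyl ketal cycloadduct 17 (not isolated)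
Conditions: 16 (2.5 equiv), toluene, 90 °C, sealed tube, Ar; then 0.1 M HCl, THF, 0 °C, short contact
Reagents that add atoms: none
Why: Normal-demand Diels–Alder reaction of the kind established for 1,1,3-trioxygenated butadienes and 2-alkylidenebenzofuran-3-ones: the γ-terminus C5' of the vinylketene acetal bonds first to C6', the β-carbon of the exocyclic enone, and the ketene acetal carbon C2' closes on C1' in the same asynchronous [4+2] event. Ring B is closed as a six-membered ring by this intermolecular cycloaddition, spiro at the furanone C2 (= C1'). Three stereocentres arise: C1' and C6' are related by suprafacial addition to the Z alkene, C5' by an unbiased endo or exo approach, so a racemic diastereomer mixture is expected and accepted because steps 9 and 10 erase every centre. The only selectivity needed is regiochemical (oxygen at C2' ortho and OMe at C4' para to C1'), and it is secured by the polarity match between the nucleophilic diene terminus and the electrophilic C6'. Dilute acid then collapses the C2' silyl methyl ketal of 17 to the ketone while the conjugated C4' methyl enol ether survives, which differentiates the two ring B oxygens; acid is chosen over base or fluoride because an alkoxide at C2' could expel the benzofuranone enolate. The temperature is well below that of an aryl prenyl ether Claisen rearrangement.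

Step 9
Reactants: 18 spiro adduct (name as in step 8)
Product: 19 methyl 2-{[2-[(tert-butyldimethylsilyloxy)methyl]-4-methoxy-3-(3-methylbut-2-enyl)-6-oxocyclohex-4-en-1-yl]oxy}-6-(3-methylbut-2-enyloxy)benzoate (racemic mixture of diastereomers)
Conditions: NaOMe (0.3 equiv), MeOH–THF, 0 → 25 °C; AcOH quench
Reagents that add atoms: methanol, CO
Why: Retro-Claisen fragmentation of the non-enolizable 1,3-diketone: methoxide adds to the strained, more electrophilic furanone ketone C3 (the ring B carbonyl C2' is a deactivated vinylogous ester), the adduct collapses by cleaving C3–C1' to the ring A methyl ester and the C1' enolate, and protonation by methanol makes the opening irreversible; the new C1' centre forms unselectively and is removed in step 10.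

Step 10
Reactants: 19 methyl 2-{[2-[(tert-butyldimethylsilyloxy)methyl]-4-methoxy-3-(3-methylbut-2-enyl)-6-oxocyclohex-4-en-1-yl]oxy}-6-(3-methylbut-2-enyloxy)benzoate
Product: 22 methyl 2-{2-[(tert-butyldimethylsilyloxy)methyl]-6-hydroxy-4-methoxy-3-(3-methylbut-2-enyl)phenoxy}-6-(3-methylbut-2-enyloxy)benzoate, via silyl dienol ether 20 (not isolated), via cyclohexadienone 21 (not isolated)
Conditions: Me3SiCl (3 equiv), then LiN(iPr)2 (1.2 equiv), THF, −78 °C; then Pd(OAc)2 (1.1 equiv), MeCN, 25 °C
Reagents that add atoms: none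
Why: Kinetic deprotonation at C1' (α' to the ketone, activated by the aryloxy group) with in situ silylation gives the cross-conjugated silyl dienol ether, and Saegusa–Ito oxidation with divalent palladium places the new double bond at C1'=C6' (the only β-hydrogen open to the C1' palladium enolate), after which the 4H-dienone tautomerizes to the phenol and all stereocentres vanish; because ring B of 20 is already a dihydroarene, a regioisomeric dienol ether would converge on the same phenol.

Step 11
Reactants: 22 methyl 2-{2-[(tert-butyldimethylsilyloxy)methyl]-6-hydroxy-4-methoxy-3-(3-methylbut-2-enyl)phenoxy}-6-(3-methylbut-2-enyloxy)benzoate; 2 prenyl bromide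
Product: 23 methyl 2-{2-[(tert-butyldimethylsilyloxy)methyl]-4-methoxy-3-(3-methylbut-2-enyl)-6-(3-methylbut-2-enyloxy)phenoxy}-6-(3-methylbut-2-enyloxy)benzoate
Conditions: 2 (1.3 equiv), K2CO3, DMF, 25 °C
Reagents that add atoms: none
Why: Williamson O-alkylation of the only free phenol; a carbonate base in a dipolar aprotic solvent favours O- over C-prenylation.

Step 12
Reactants: 23 methyl 2-{2-[(tert-butyldimethylsilyloxy)methyl]-4-methoxy-3-(3-methylbut-2-enyl)-6-(3-methylbut-2-enyloxy)phenoxy}-6-(3-methylbut-2-enyloxy)benzoate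
Product: 24 methyl 2-[2-(hydroxymethyl)-4-methoxy-3-(3-methylbut-2-enyl)-6-(3-methylbut-2-enyloxy)phenoxy]-6-(3-methylbut-2-enyloxy)benzoate (target, CNP0500611.0)
Conditions: Bu4NF (1.5 equiv), AcOH (1.5 equiv), THF, 0 → 25 °C
Reagents that add atoms: none
Why: Fluoride-mediated cleavage of the primary silyl ether; buffering with AcOH keeps the freed benzylic alkoxide from attacking the ring A ester (eight-membered lactonization).

Compound list
1 | methyl 2,6-dihydroxybenzoate | COC(=O)c1c(O)cccc1O | starting material
2 | prenyl bromide (1-bromo-3-methylbut-2-ene) | CC(C)=CCBr | starting material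
3 | methyl 2-hydroxy-6-(3-methylbut-2-enyloxy)benzoate | COC(=O)c1c(O)cccc1OCC=C(C)C | intermediate
4 | methyl bromoacetate | COC(=O)CBr | starting material
5 | methyl 2-(2-methoxy-2-oxoethoxy)-6-(3-methylbut-2-enyloxy)benzoate | COC(=O)COc1cccc(OCC=C(C)C)c1C(=O)OC | intermediate
6 | methyl 3-hydroxy-4-(3-methylbut-2-enyloxy)benzofuran-2-carboxylate (not isolated) | COC(=O)c1oc2cccc(OCC=C(C)C)c2c1O | intermediate
7 | 3-hydroxy-4-(3-methylbut-2-enyloxy)benzofuran-2-carboxylic acid (not isolated) | OC(=O)c1oc2cccc(OCC=C(C)C)c2c1O | intermediate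
8 | 4-(3-methylbut-2-enyloxy)benzofuran-3(2H)-one | O=C1COc2cccc(OCC=C(C)C)c21 | intermediate
9 | (tert-butyldimethylsilyloxy)acetaldehyde | CC(C)(C)[Si](C)(C)OCC=O | starting material
10 | 2-[2-(tert-butyldimethylsilyloxy)-1-hydroxyethyl]-4-(3-methylbut-2-enyloxy)benzofuran-3(2H)-one (racemic diastereomer mixture, not isolated) | O=C1c2c(OCC=C(C)C)cccc2OC1C(O)CO[Si](C)(C)C(C)(C)C | intermediate
11 | (2Z)-2-[2-(tert-butyldimethylsilyloxy)ethylidene]-4-(3-methylbut-2-enyloxy)benzofuran-3(2H)-one | O=C1c2c(OCC=C(C)C)cccc2O/C1=C\CO[Si](C)(C)C(C)(C)C | intermediate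
12 | methyl acetoacetate | COC(=O)CC(C)=O | starting material
13 | methyl 7-methyl-3-oxooct-6-enoate | COC(=O)CC(=O)CCC=C(C)C | intermediate
14 | methyl 3,3-dimethoxy-7-methyloct-6-enoate (not isolated) | COC(=O)CC(OC)(OC)CCC=C(C)C | intermediate
15 | methyl (2E)-3-methoxy-7-methylocta-2,6-dienoate | COC(=O)/C=C(/OC)CCC=C(C)C | intermediate
16 | (3Z)-1,3-dimethoxy-7-methyl-1-(trimethylsilyloxy)octa-1,3,6-triene | COC(O[Si](C)(C)C)=C/C(OC)=C/CC=C(C)C | intermediate
17 | 6'-[(tert-butyldimethylsilyloxy)methyl]-2',4'-dimethoxy-5'-(3-methylbut-2-enyl)-4-(3-methylbut-2-enyloxy)-2'-(trimethylsilyloxy)-3H-spiro[benzofuran-2,1'-cyclohex[3]en]-3-one (racemic diastereomer mixture, not isolated) | O=C1c2c(OCC=C(C)C)cccc2OC13C(OC)(O[Si](C)(C)C)C=C(OC)C(CC=C(C)C)C3CO[Si](C)(C)C(C)(C)C | intermediate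
18 | 6'-[(tert-butyldimethylsilyloxy)methyl]-4'-methoxy-5'-(3-methylbut-2-enyl)-4-(3-methylbut-2-enyloxy)-3H-spiro[benzofuran-2,1'-cyclohex[3]ene]-2',3-dione (racemic diastereomer mixture) | O=C1c2c(OCC=C(C)C)cccc2OC13C(=O)C=C(OC)C(CC=C(C)C)C3CO[Si](C)(C)C(C)(C)C | intermediate
19 | methyl 2-{[2-[(tert-butyldimethylsilyloxy)methyl]-4-methoxy-3-(3-methylbut-2-enyl)-6-oxocyclohex-4-en-1-yl]oxy}-6-(3-methylbut-2-enyloxy)benzoate (racemic diastereomer mixture) | COC(=O)c1c(OCC=C(C)C)cccc1OC1C(=O)C=C(OC)C(CC=C(C)C)C1CO[Si](C)(C)C(C)(C)C | intermediate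
20 | methyl 2-{[6-[(tert-butyldimethylsilyloxy)methyl]-4-methoxy-5-(3-methylbut-2-enyl)-2-(trimethylsilyloxy)cyclohexa-1,3-dien-1-yl]oxy}-6-(3-methylbut-2-enyloxy)benzoate (racemic diastereomer mixture, not isolated) | COC(=O)c1c(OCC=C(C)C)cccc1OC1=C(O[Si](C)(C)C)C=C(OC)C(CC=C(C)C)C1CO[Si](C)(C)C(C)(C)C | intermediate
21 | methyl 2-{[2-[(tert-butyldimethylsilyloxy)methyl]-4-methoxy-3-(3-methylbut-2-enyl)-6-oxocyclohexa-1,4-dien-1-yl]oxy}-6-(3-methylbut-2-enyloxy)benzoate (racemic, not isolated) | COC(=O)c1c(OCC=C(C)C)cccc1OC1=C(CO[Si](C)(C)C(C)(C)C)C(CC=C(C)C)C(OC)=CC1=O | intermediate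
22 | methyl 2-{2-[(tert-butyldimethylsilyloxy)methyl]-6-hydroxy-4-methoxy-3-(3-methylbut-2-enyl)phenoxy}-6-(3-methylbut-2-enyloxy)benzoate | COC(=O)c1c(OCC=C(C)C)cccc1Oc1c(O)cc(OC)c(CC=C(C)C)c1CO[Si](C)(C)C(C)(C)C | intermediate
23 | methyl 2-{2-[(tert-butyldimethylsilyloxy)methyl]-4-methoxy-3-(3-methylbut-2-enyl)-6-(3-methylbut-2-enyloxy)phenoxy}-6-(3-methylbut-2-enyloxy)benzoate | COC(=O)c1c(OCC=C(C)C)cccc1Oc1c(OCC=C(C)C)cc(OC)c(CC=C(C)C)c1CO[Si](C)(C)C(C)(C)C | intermediate
24 | methyl 2-[2-(hydroxymethyl)-4-methoxy-3-(3-methylbut-2-enyl)-6-(3-methylbut-2-enyloxy)phenoxy]-6-(3-methylbut-2-enyloxy)benzoate | COC(=O)c1c(OCC=C(C)C)cccc1Oc1c(OCC=C(C)C)cc(OC)c(CC=C(C)C)c1CO | target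

Total step count: 12. Longest linear sequence: 9 steps (steps 1–4 and 8–12); the diene branch (steps 5–7) joins at step 8.

Steps most likely to fail

1. Step 8. The cycloaddition joins two substituted termini (C5' and C6') and may be slow. Meanwhile the diene could lose its silyl group, or the reaction could stop at the open-chain conjugate adduct after silyl transfer, without ring closure.

2. Step 9. Methoxide may instead add to the ring B carbonyl C2' and expel the benzofuranone enolate, cleaving C1'–C2' in place of C3–C1'. Slow methanolysis could also let base-induced ring opening through γ-deprotonation at C5' compete. The fallback makes the cleavage aromatization-driven. It sets out from 18 and returns at phenol 22, replacing steps 9 and 10.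
 - Soft enolization (Me3SiOTf, Et3N, CH2Cl2, 0 °C) deprotonates at C5', because C1' is quaternary. It should give the spiro silyl dienol ether 6'-[(tert-butyldimethylsilyloxy)methyl]-4'-methoxy-5'-(3-methylbut-2-enyl)-4-(3-methylbut-2-enyloxy)-2'-(trimethylsilyloxy)-3H-spiro[benzofuran-2,1'-cyclohexa[2,4]dien]-3-one F1.
 - Pd(OAc)2 in MeCN (Saegusa–Ito oxidation in its vinylogous form) should give the spiro dienone 6'-[(tert-butyldimethylsilyloxy)methyl]-4'-methoxy-5'-(3-methylbut-2-enyl)-4-(3-methylbut-2-enyloxy)-3H-spiro[benzofuran-2,1'-cyclohexa[3,5]diene]-2',3-dione F2.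
 - NaOMe in MeOH at 0 °C then cleaves C3–C1' with ring B leaving as a phenoxide, so aromatization both drives and directs the fragmentation. Acidification gives 22.

3. Step 4. A second benzofuranone enolate may add in conjugate fashion to the freshly formed alkylidene, or the exocyclic double bond may migrate toward the silyloxy carbon on the basic surface. The fallback separates addition from dehydration. It sets out from 8 and 9 and returns at 11.
 - The lithium enolate of 8 (LiN(SiMe3)2, THF, −78 °C) is added to 9, and the aldol 10 is isolated after a cold NH4Cl quench.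
 - Mesylation (MsCl, Et3N, CH2Cl2, 0 °C) gives the mesylate 2-(tert-butyldimethylsilyloxy)-1-[3-oxo-4-(3-methylbut-2-enyloxy)-2,3-dihydrobenzofuran-2-yl]ethyl methanesulfonate F3.
 - DBU at 25 °C eliminates methanesulfonate by an E1cB path to the Z alkylidene 11.

Further compounds
F1 | step 9 | 6'-[(tert-butyldimethylsilyloxy)methyl]-4'-methoxy-5'-(3-methylbut-2-enyl)-4-(3-methylbut-2-enyloxy)-2'-(trimethylsilyloxy)-3H-spiro[benzofuran-2,1'-cyclohexa[2,4]dien]-3-one (racemic diastereomer mixture) | O=C1c2c(OCC=C(C)C)cccc2OC13C(O[Si](C)(C)C)=CC(OC)=C(CC=C(C)C)C3CO[Si](C)(C)C(C)(C)C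
F2 | step 9 | 6'-[(tert-butyldimethylsilyloxy)methyl]-4'-methoxy-5'-(3-methylbut-2-enyl)-4-(3-methylbut-2-enyloxy)-3H-spiro[benzofuran-2,1'-cyclohexa[3,5]diene]-2',3-dione (racemic) | O=C1c2c(OCC=C(C)C)cccc2OC13C(=O)C=C(OC)C(CC=C(C)C)=C3CO[Si](C)(C)C(C)(C)C
F3 | step 4 | 2-(tert-butyldimethylsilyloxy)-1-[3-oxo-4-(3-methylbut-2-enyloxy)-2,3-dihydrobenzofuran-2-yl]ethyl methanesulfonate (racemic diastereomer mixture) | O=C1c2c(OCC=C(C)C)cccc2OC1C(OS(C)(=O)=O)CO[Si](C)(C)C(C)(C)C
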